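**Retrosynthetic overview**
- Rings: none is formed. Both rings B come from 4-vinylguaiacol 1 (used as benzyl ether 2). Both rings A come already joined through the future bridge carbon in commercial benzophenone-6 3 (used as dibenzyl ether 4).
- Key disconnection: both ring A C(aryl)–CH2 bonds of the two ArCH2CH2Ar links, made together by a twofold ketone-directed ortho-C–H addition of 4 across styrene 2 (through 5) to give ketone 6.
- The carbonyl is a traceless director. In 3 it already sits ortho to OH and para to OMe on both rings, so the regiochemistry that a gigantol/formaldehyde condensation leaves open is fixed from the start.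
- Endgame: the C=O is erased, 6 → benzhydrol 7 → (through 8) target 9, by hydride reduction and one global hydrogenolysis.

Assumption: the target has no stereocentre and no stereogenic double bond (it is achiral), so "single enantiomer" is read as the compound exactly as drawn; 1, 3 and benzyl bromide are taken as commercial.

**Route**

Step 1
Reactants: 1 2-methoxy-4-vinylphenol (4-vinylguaiacol)
Product: 2 1-(benzyloxy)-2-methoxy-4-vinylbenzene
Conditions: BnBr (1.1 equiv), K2CO3 (1.5 equiv), BHT (trace), acetone, 50 °C, dark
Reagents that add atoms: benzyl bromide, BrCc1ccccc1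
Why: Williamson ether synthesis (SN2 O-benzylation of the phenoxide) under mild carbonate conditions, with a radical inhibitor to keep the styrene from polymerising.

Step 2
Reactants: 3 bis(2-hydroxy-4-methoxyphenyl)methanone (benzophenone-6)
Product: 4 bis[2-(benzyloxy)-4-methoxyphenyl]methanone
Conditions: BnBr (2.5 equiv), K2CO3 (4 equiv), DMF, 70 °C
Reagents that add atoms: benzyl bromide, BrCc1ccccc1
Why: Williamson ether synthesis; the carbonyl-chelated ortho-phenols need DMF and heat but alkylate cleanly, and capping them prevents a dead ruthenium aryloxide chelate in step 3.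

Step 3
Reactants: 4 bis[2-(benzyloxy)-4-methoxyphenyl]methanone; 2 1-(benzyloxy)-2-methoxy-4-vinylbenzene (4 equiv used, two molecules incorporated)
Product: 6 bis{2-(benzyloxy)-6-[2-(4-(benzyloxy)-3-methoxyphenyl)ethyl]-4-methoxyphenyl}methanone, via mono-alkylated ketone 5 (not isolated)
Conditions: [RuCl2(p-cymene)]2 (5 mol %), P(4-CF3C6H4)3 (30 mol %), HCO2Na (60 mol %), toluene, 140 °C, sealed tube, Ar, 48 h, 2 added in portions
Reagents that add atoms: none
Why: Murai-type ketone-directed C–H alkylation (chelation-assisted ortho-hydroarylation of an alkene): formate converts the divalent ruthenium chloride dimer into a low-valent ruthenium hydride/phosphine catalyst, the carbonyl oxygen steers it into the single free ortho C–H of one ring A and then of the other, the styrene inserts into Ru–H, and C–C reductive elimination from the less hindered primary alkyl (favoured by the electron-poor phosphine) gives the linear ArCH2CH2Ar link with no co-product.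

Step 4
Reactants: 6 bis{2-(benzyloxy)-6-[2-(4-(benzyloxy)-3-methoxyphenyl)ethyl]-4-methoxyphenyl}methanone
Product: 7 bis{2-(benzyloxy)-6-[2-(4-(benzyloxy)-3-methoxyphenyl)ethyl]-4-methoxyphenyl}methanol
Conditions: LiAlH4 (2 equiv), THF, 0 °C to reflux; then H2O, 15% aq. NaOH; chromatography on Et3N-washed silica
Reagents that add atoms: none
Why: Nucleophilic hydride reduction of a diaryl ketone, in which the small hydride donor LiAlH4 can still reach the tetra-ortho-substituted carbonyl while benzyl and methyl ethers are inert; the carbinol carbon carries two identical aryl groups, so no stereocentre arises.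

Step 5
Reactants: 7 bis{2-(benzyloxy)-6-[2-(4-(benzyloxy)-3-methoxyphenyl)ethyl]-4-methoxyphenyl}methanol
Product: 9 2,2'-methylenebis{3-[2-(4-hydroxy-3-methoxyphenyl)ethyl]-5-methoxyphenol} (CNP0078998.0), via tetraphenol benzhydrol 8 (not isolated)
Conditions: H2 (4 bar), Pd(OH)2/C (20 wt %), EtOAc/AcOH 5:1, rt to 40 °C
Reagents that add atoms: none
Why: Heterogeneous catalytic hydrogenolysis, in which palladium cleaves the four ArO–CH2Ph bonds and, in the acetic acid medium, the doubly benzylic C–OH activated by ortho-hydroxy and para-methoxy donors on both rings, while aryl methyl ethers, the arenes and the diarylmethane C–C bonds are inert.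

**Compound list**
1 | 2-methoxy-4-vinylphenol (4-vinylguaiacol) | C=Cc1ccc(O)c(OC)c1 | starting material
2 | 1-(benzyloxy)-2-methoxy-4-vinylbenzene | C=Cc1ccc(OCc2ccccc2)c(OC)c1 | intermediate
3 | bis(2-hydroxy-4-methoxyphenyl)methanone (benzophenone-6) | COc1ccc(C(=O)c2ccc(OC)cc2O)c(O)c1 | starting material
4 | bis[2-(benzyloxy)-4-methoxyphenyl]methanone | COc1ccc(C(=O)c2ccc(OC)cc2OCc2ccccc2)c(OCc2ccccc2)c1 | intermediate
5 | [2-(benzyloxy)-4-methoxyphenyl]{2-(benzyloxy)-6-[2-(4-(benzyloxy)-3-methoxyphenyl)ethyl]-4-methoxyphenyl}methanone | COc1ccc(C(=O)c2c(CCc3ccc(OCc4ccccc4)c(OC)c3)cc(OC)cc2OCc2ccccc2)c(OCc2ccccc2)c1 | intermediate (not isolated)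
6 | bis{2-(benzyloxy)-6-[2-(4-(benzyloxy)-3-methoxyphenyl)ethyl]-4-methoxyphenyl}methanone | O=C(c1c(CCc2ccc(OCc3ccccc3)c(OC)c2)cc(OC)cc1OCc1ccccc1)c1c(CCc2ccc(OCc3ccccc3)c(OC)c2)cc(OC)cc1OCc1ccccc1 | intermediate
7 | bis{2-(benzyloxy)-6-[2-(4-(benzyloxy)-3-methoxyphenyl)ethyl]-4-methoxyphenyl}methanol | OC(c1c(CCc2ccc(OCc3ccccc3)c(OC)c2)cc(OC)cc1OCc1ccccc1)c1c(CCc2ccc(OCc3ccccc3)c(OC)c2)cc(OC)cc1OCc1ccccc1 | intermediate
8 | bis{2-hydroxy-6-[2-(4-hydroxy-3-methoxyphenyl)ethyl]-4-methoxyphenyl}methanol | OC(c1c(CCc2ccc(O)c(OC)c2)cc(OC)cc1O)c1c(CCc2ccc(O)c(OC)c2)cc(OC)cc1O | intermediate (not isolated)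
9 | 2,2'-methylenebis{3-[2-(4-hydroxy-3-methoxyphenyl)ethyl]-5-methoxyphenol} | COc1cc(O)c(Cc2c(O)cc(OC)cc2CCc2ccc(O)c(OC)c2)c(CCc2ccc(O)c(OC)c2)c1 | target

**Totals**
Total step count: 5. Longest linear sequence: 4 steps (3 → 4 → 6 → 7 → 9, or equally 1 → 2 → 6 → 7 → 9).

**Three steps most likely to fail, with fallbacks**

Step 3 (twofold hydroarylation) is the main risk. A twofold Murai alkylation on a 2,2'-dialkoxybenzophenone is an untested extension of the known reaction. It may stall at 5 because the second C–C bond creates a tetra-ortho-substituted benzophenone. It may also give branched isomers, let the low-valent ruthenium insert into an ortho ArO–Bn bond, or lose 2 to thermal polymerisation.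

The fallback sets out from 4 (with 2) and returns at 6. It replaces redox-neutral hydroarylation by dehydrogenative (Fujiwara–Moritani-type) ortho-alkenylation. Compounds 4 and 2 are heated with [RuCl2(p-cymene)]2 (5 mol %), AgSbF6 (20 mol %) and Cu(OAc)2·H2O (30 mol %) under air in 1,2-dichloroethane at 110 °C. A cationic divalent ruthenium acetate metalates each ortho C–H by carboxylate-assisted deprotonation. The styrene can then only insert with the aryl group going to its terminal carbon, and β-hydride elimination gives the bis-(E)-stilbene ketone bis{2-(benzyloxy)-6-[(E)-2-(4-(benzyloxy)-3-methoxyphenyl)ethenyl]-4-methoxyphenyl}methanone F1. Diimide reduction (TsNHNH2, NaOAc, THF/H2O, reflux) saturates the two C=C bonds without touching benzyl ethers or the hindered ketone, giving 6.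

Step 5 (global hydrogenolysis) is the second risk. The crowded benzhydrylic C–OH may resist hydrogenolysis so that the reaction stops at 8. Alternatively 8 may ionise in acetic acid and cyclise onto ring B to a seven-membered ring.

The fallback sets out from 7 and returns at 9. It separates the two tasks. Ionic deoxygenation (Et3SiH in large excess, BF3·OEt2, CH2Cl2, −40 °C) traps the strongly stabilised benzhydryl cation with hydride, giving the tetrabenzyl diarylmethane bis{2-(benzyloxy)-6-[2-(4-(benzyloxy)-3-methoxyphenyl)ethyl]-4-methoxyphenyl}methane F3. Plain debenzylation (H2 1 atm, Pd/C, EtOAc/MeOH, rt) then gives 9.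

Step 4 (hydride reduction) is the third risk. The tetra-ortho-substituted carbonyl may resist LiAlH4, or the very ionisable benzhydrol 7 may not survive isolation.

The fallback sets out from 6 and returns at 9. It skips the alcohol. Hydrogenolysis first (H2 1 atm, Pd/C, EtOAc/MeOH, rt) gives the free tetraphenol ketone bis{2-hydroxy-6-[2-(4-hydroxy-3-methoxyphenyl)ethyl]-4-methoxyphenyl}methanone F2; any over-reduced material at this stage is 8 or 9 and therefore productive. Ionic hydrogenation (Et3SiH in excess, CF3CO2H/CH2Cl2, 0 °C to rt) then takes the ortho-hydroxy, para-methoxy-activated carbonyl through the protonated ketone and the benzhydryl cation directly to the CH2 bridge of 9. The excess silane is there to outrun cationic cyclisation onto ring B.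

**Further compounds**
F1 | step 3 | bis{2-(benzyloxy)-6-[(E)-2-(4-(benzyloxy)-3-methoxyphenyl)ethenyl]-4-methoxyphenyl}methanone | O=C(c1c(/C=C/c2ccc(OCc3ccccc3)c(OC)c2)cc(OC)cc1OCc1ccccc1)c1c(/C=C/c2ccc(OCc3ccccc3)c(OC)c2)cc(OC)cc1OCc1ccccc1
F2 | step 4 | bis{2-hydroxy-6-[2-(4-hydroxy-3-methoxyphenyl)ethyl]-4-methoxyphenyl}methanone | O=C(c1c(CCc2ccc(O)c(OC)c2)cc(OC)cc1O)c1c(CCc2ccc(O)c(OC)c2)cc(OC)cc1O
F3 | step 5 | bis{2-(benzyloxy)-6-[2-(4-(benzyloxy)-3-methoxyphenyl)ethyl]-4-methoxyphenyl}methane | C(c1c(CCc2ccc(OCc3ccccc3)c(OC)c2)cc(OC)cc1OCc1ccccc1)c1c(CCc2ccc(OCc3ccccc3)c(OC)c2)cc(OC)cc1OCc1ccccc1
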